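**Plan**

- Retrosynthesis cuts the polyene at C11'=C12' and C11=C12 (two Wittig bonds), giving an ε-ring C15 phosphonium salt, the C10 trienedial and a furanoid C15 phosphonium salt. The ε-unit is cut further at C9'–C10' and C7'=C8' back to (R)-α-cyclocitral, and its C6'–C7' bond is traced to a C4'–O bond.
- Enabling feature: C6' of the ε-ring cyclohexene is a tertiary allylic stereocentre lying between quaternary C1' and the C4'=C5' alkene, so the C6'–C7' bond can be delivered from an oxygen on C4' by a [2,3]-shift with allylic transposition.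
- Forward ring order: the ε-half cyclohexene is made first by annulation (step 1). In the other half the cyclohexene of β-cyclocitral is epoxidised at C5=C6, and the dihydrofuran ring closes by O–C8 bond formation (step 14).
- Chain assembly: furanoid C15 ylide + C10 dialdehyde gives the C25 aldehyde (C11=C12), and the ε-ring C15 ylide is joined last (C11'=C12').
- Stereochemistry: C6' comes from an oxazaborolidine-set carbinol relayed by suprafacial 1,3-transfer. C5 comes from a Sharpless epoxidation. C8 is not controlled by the ring closure, so the (8R) isomer is taken from the epimer pair by chromatography and the other isomer is re-equilibrated with acid. E-alkenes come from Horner–Wadsworth–Emmons and Wittig steps with thermal equilibration.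

Key step: step 4

Assumption: the target is read from the SMILES as the all-E polyene with (5R,8R,6'R) configuration; carotenoid numbering is used, unprimed for the furanoid half and primed for the ε-ring half.

Step 1
Reactants: 1 2-methylpropanal; 2 pent-1-en-3-one
Product: 4 2,4,4-trimethylcyclohex-2-en-1-one, via keto aldehyde 3 (not isolated)
Conditions: conc. H2SO4 (cat.), neat, 45–50 °C; then toluene, reflux, Dean–Stark
Reagents that add atoms: none
Why: Acid-catalysed Michael addition of the aldehyde enol to the enone followed by intramolecular aldol condensation (Robinson-type annulation) should give the enone, because the quaternary α-carbon of 3 leaves only the ethyl-ketone methylene to close a six-membered ring; no stereocentre is formed.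

Step 2
Reactants: 4 2,4,4-trimethylcyclohex-2-en-1-one
Product: 5 (1S)-2,4,4-trimethylcyclohex-2-en-1-ol
Conditions: (3aR)-1-methyl-3,3-diphenyltetrahydro-1H,3H-pyrrolo[1,2-c][1,3,2]oxazaborole (10 mol %), BH3·SMe2, THF, −20 °C; MeOH
Reagents that add atoms: none
Why: In this Corey–Bakshi–Shibata reduction the ketone should bind the ring boron with its α-methylvinyl arm as the large group, so the nitrogen-bound borane delivers hydride 1,2 to the face that gives the (S)-carbinol, by the same model that turns acetophenone into the (R)-alcohol with the enantiomeric catalyst.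

Step 3
Reactants: 5 (1S)-2,4,4-trimethylcyclohex-2-en-1-ol; 6 tributyl(iodomethyl)stannane
Product: 7 tributyl({[(1S)-2,4,4-trimethylcyclohex-2-en-1-yl]oxy}methyl)stannane
Conditions: KH, THF, 0 °C; then 6, 18-crown-6 (cat.), 0 °C → rt
Reagents that add atoms: none
Why: Williamson etherification of the potassium alkoxide with the primary α-stannyl iodide is a plain SN2 alkylation at the reagent carbon, so the carbinol configuration is untouched.

Step 4
Reactants: 7 tributyl({[(1S)-2,4,4-trimethylcyclohex-2-en-1-yl]oxy}methyl)stannane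
Product: 9 [(1R)-2,6,6-trimethylcyclohex-2-en-1-yl]methanol, via alkoxymethyllithium 8 (not isolated)
Conditions: n-BuLi (1.2 equiv), THF, −78 °C, then −78 → −20 °C; H2O
Reagents that add atoms: none
Why: Tin–lithium exchange should give the unstabilised α-alkoxymethyllithium 8, which undergoes a concerted [2,3]-sigmatropic shift through a five-membered envelope transition state in which the carbanion carbon bonds to C6' while the C4'–O bond breaks and the alkene moves to C4'=C5'. The closest known reaction type is the Wittig–Still rearrangement of stannylmethyl ethers of cyclohex-2-enols with 1,3-chirality transfer. No ring is closed; only the transition state is cyclic. The new stereocentre C6' is controlled by the carbinol centre C4': the short O–CH2 tether lets the carbanion reach only the ring face that carried the oxygen, so the shift is suprafacial and the (S)-ether should give (R) at C6'. The step needs [2,3]- over [1,2]-shift and over simple quenching of the carbanion, and it must form a bond beside quaternary C1'; the low temperature, the pseudoaxial C–O bond of the half-chair (which overlaps with the alkene on the face away from the pseudoaxial methyl of C1') and the minimal size of the migrating CH2 should secure this.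

Step 5
Reactants: 9 [(1R)-2,6,6-trimethylcyclohex-2-en-1-yl]methanol
Product: 10 (1R)-2,6,6-trimethylcyclohex-2-ene-1-carbaldehyde
Conditions: Dess–Martin periodinane, NaHCO3, CH2Cl2, 0 °C → rt; used at once without chromatography
Reagents that add atoms: none
Why: Buffered Dess–Martin oxidation works under near-neutral conditions, so the aldehyde should form without enolisation at C6' and without migration of the ring alkene into conjugation.

Step 6
Reactants: 10 (1R)-2,6,6-trimethylcyclohex-2-ene-1-carbaldehyde
Product: 11 (3E)-4-[(1R)-2,6,6-trimethylcyclohex-2-en-1-yl]but-3-en-2-one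
Conditions: (EtO)2P(O)CH2C(O)CH3 (1.3 equiv), NaH (1.2 equiv), THF, 0 °C; then 10, 0 °C → rt
Reagents that add atoms: diethyl (2-oxopropyl)phosphonate, CCOP(=O)(CC(C)=O)OCC
Why: Horner–Wadsworth–Emmons olefination with the stabilised ketophosphonate anion, kept free of excess hydride, should add to the aldehyde faster than it removes the hindered C6' proton and should give the (E)-enone through the usual thermodynamic oxaphosphetane control.

Step 7
Reactants: 11 (3E)-4-[(1R)-2,6,6-trimethylcyclohex-2-en-1-yl]but-3-en-2-one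
Product: 12 (1E)-3-methyl-1-[(1R)-2,6,6-trimethylcyclohex-2-en-1-yl]penta-1,4-dien-3-ol
Conditions: CH2=CHMgBr, THF, −20 → 0 °C; aq. NH4Cl
Reagents that add atoms: vinylmagnesium bromide, C=C[Mg]Br
Why: Grignard 1,2-addition to the enone carbonyl should give the tertiary bis-allylic alcohol as both carbinol epimers, which is of no consequence because that centre is erased in step 8, while C6' is not involved.

Step 8
Reactants: 12 (1E)-3-methyl-1-[(1R)-2,6,6-trimethylcyclohex-2-en-1-yl]penta-1,4-dien-3-ol
Product: 13 {(2E,4E)-3-methyl-5-[(1R)-2,6,6-trimethylcyclohex-2-en-1-yl]penta-2,4-dien-1-yl}triphenylphosphonium bromide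
Conditions: PPh3·HBr, MeOH, 0 °C → rt; crystallise from EtOAc
Reagents that add atoms: triphenylphosphine hydrobromide, [Br-].c1ccc(cc1)[PH+](c1ccccc1)c1ccccc1
Why: Ionisation of the tertiary alcohol to a pentadienyl cation and capture by triphenylphosphine at the unhindered primary terminus (SN1' allylic transposition, the standard route to C15 ionylidene phosphonium salts) should give the salt, with the more stable 2E geometry enriched by crystallisation and C6' outside the reacting system.

Step 9
Reactants: 14 2,6,6-trimethylcyclohex-1-ene-1-carbaldehyde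
Product: 15 (2,6,6-trimethylcyclohex-1-en-1-yl)methanol
Conditions: NaBH4, MeOH, 0 °C
Reagents that add atoms: none
Why: Borohydride 1,2-reduction of the hindered conjugated aldehyde should give the allylic alcohol needed for a directed epoxidation; no stereocentre is formed.

Step 10
Reactants: 15 (2,6,6-trimethylcyclohex-1-en-1-yl)methanol
Product: 16 [(1R,6R)-2,2,6-trimethyl-7-oxabicyclo[4.1.0]heptan-1-yl]methanol
Conditions: Ti(OiPr)4 (cat.), D-(−)-diethyl tartrate, t-BuOOH, 4 Å molecular sieves, CH2Cl2, −20 °C
Reagents that add atoms: tert-butyl hydroperoxide, CC(C)(C)OO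
Why: In this Sharpless asymmetric epoxidation the titanium tartrate complex binds the allylic hydroxyl and delivers the peroxide oxygen to one alkene face, and D-(−)-tartrate is chosen because it uses the face opposite to the one by which L-(+)-tartrate turns geraniol into its (2S,3S)-epoxide, which here should set both epoxide carbons at once with (R) at the methyl-bearing carbon (C5 of the target).

Step 11
Reactants: 16 [(1R,6R)-2,2,6-trimethyl-7-oxabicyclo[4.1.0]heptan-1-yl]methanol
Product: 17 (1S,6R)-2,2,6-trimethyl-7-oxabicyclo[4.1.0]heptane-1-carbaldehyde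
Conditions: Dess–Martin periodinane, NaHCO3, CH2Cl2, 0 °C → rt
Reagents that add atoms: none
Why: Buffered Dess–Martin oxidation of the neopentyl-type epoxy alcohol should give the aldehyde, which has no α-hydrogen, without acid that could open the epoxide (the descriptor at C1 changes only through ligand priorities).

Step 12
Reactants: 17 (1S,6R)-2,2,6-trimethyl-7-oxabicyclo[4.1.0]heptane-1-carbaldehyde
Product: 18 ethyl (2E,4E)-3-methyl-5-[(1S,6R)-2,2,6-trimethyl-7-oxabicyclo[4.1.0]heptan-1-yl]penta-2,4-dienoate
Conditions: (EtO)2P(O)CH2C(CH3)=CHCO2Et, NaH, THF, 0 °C; then 17, 0 °C → rt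
Reagents that add atoms: ethyl (2E)-4-(diethoxyphosphoryl)-3-methylbut-2-enoate, CCOC(=O)/C=C(\C)CP(=O)(OCC)OCC
Why: Vinylogous Horner–Wadsworth–Emmons olefination of the non-enolisable aldehyde should form the new C7=C8 bond as the E isomer and carry the 2E geometry of the reagent through, any 2Z material being removed by chromatography, while the epoxide centres are not touched.

Step 13
Reactants: 18 ethyl (2E,4E)-3-methyl-5-[(1S,6R)-2,2,6-trimethyl-7-oxabicyclo[4.1.0]heptan-1-yl]penta-2,4-dienoate
Product: 19 (2E,4E)-3-methyl-5-[(1S,6R)-2,2,6-trimethyl-7-oxabicyclo[4.1.0]heptan-1-yl]penta-2,4-dien-1-ol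
Conditions: i-Bu2AlH (2.5 equiv), CH2Cl2, −78 °C; aq. potassium sodium tartrate
Reagents that add atoms: none
Why: 1,2-Reduction of the conjugated ester with i-Bu2AlH at low temperature should stop at the dienol and leave the fully substituted epoxide intact, giving an electron-rich diene for the next step.

Step 14
Reactants: 19 (2E,4E)-3-methyl-5-[(1S,6R)-2,2,6-trimethyl-7-oxabicyclo[4.1.0]heptan-1-yl]penta-2,4-dien-1-ol
Product: 20 (2E)-3-[(2R,7aR)-4,4,7a-trimethyl-2,4,5,6,7,7a-hexahydro-1-benzofuran-2-yl]but-2-en-1-ol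
Conditions: camphor-10-sulfonic acid (cat.), CH2Cl2, −40 → −20 °C; Et3N; chromatography on Et3N-washed silica
Reagents that add atoms: none
Why: Acid opens the allylic C6–O bond of the vinyl epoxide to a tertiary dienyl cation that the oxygen left on C5 captures at C8 (the epoxide-to-furanoid rearrangement of 5,6-epoxy polyenes, a five-membered closure by cation capture), so C5 keeps its (R) configuration because its C–O bond never breaks, whereas C8 has no built-in control since the cation can close on either face after a ring flip; both C8 epimers are therefore expected, the (8R) isomer 20 with the side chain trans to the C5 methyl is isolated by chromatography, and the (8S) isomer can be returned to the same acid, which re-equilibrates C8 through the doubly allylic cation.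

Step 15
Reactants: 20 (2E)-3-[(2R,7aR)-4,4,7a-trimethyl-2,4,5,6,7,7a-hexahydro-1-benzofuran-2-yl]but-2-en-1-ol
Product: 22 (2R,7aR)-2-[(2E)-4-bromobut-2-en-2-yl]-4,4,7a-trimethyl-2,4,5,6,7,7a-hexahydro-1-benzofuran, via allylic mesylate 21 (not isolated)
Conditions: MsCl, Et3N, THF, −40 °C; then LiBr, 0 °C
Reagents that add atoms: lithium bromide, [Li+].[Br-]; methanesulfonyl chloride, CS(=O)(=O)Cl (its atoms remain only in 21)
Why: Mesylation and SN2 displacement by bromide under basic to neutral conditions should give the primary allylic bromide without the acid that would re-ionise the doubly allylic C8–O bond.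

Step 16
Reactants: 22 (2R,7aR)-2-[(2E)-4-bromobut-2-en-2-yl]-4,4,7a-trimethyl-2,4,5,6,7,7a-hexahydro-1-benzofuran
Product: 23 {(2E)-3-[(2R,7aR)-4,4,7a-trimethyl-2,4,5,6,7,7a-hexahydro-1-benzofuran-2-yl]but-2-en-1-yl}triphenylphosphonium bromide
Conditions: PPh3, toluene, rt, dark
Reagents that add atoms: triphenylphosphine, c1ccc(cc1)P(c1ccccc1)c1ccccc1
Why: SN2 quaternisation of triphenylphosphine by the primary allylic bromide should give the salt, which precipitates from toluene, with the alkene geometry and both ring stereocentres unchanged.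

Step 17
Reactants: 23 {(2E)-3-[(2R,7aR)-4,4,7a-trimethyl-2,4,5,6,7,7a-hexahydro-1-benzofuran-2-yl]but-2-en-1-yl}triphenylphosphonium bromide; 24 (2E,4E,6E)-2,7-dimethylocta-2,4,6-trienedial
Product: 26 (2E,4E,6E,8E,10E)-2,7-dimethyl-11-[(2R,7aR)-4,4,7a-trimethyl-2,4,5,6,7,7a-hexahydro-1-benzofuran-2-yl]dodeca-2,4,6,8,10-pentaenal, via furanoid ylide 25 (not isolated)
Conditions: 24 (3 equiv), NaOMe added slowly, MeOH/CH2Cl2, 0 °C → rt; then heptane, reflux
Reagents that add atoms: none
Why: Wittig olefination of one formyl group should stop at the mono-adduct because the dialdehyde is in excess and the remaining aldehyde of the product is deactivated by the longer polyene, the tertiary alkoxide being too poor a leaving group for ring opening of the ylide, and warming converts any cis geometry at the new C11=C12 bond to E.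

Step 18
Reactants: 26 (2E,4E,6E,8E,10E)-2,7-dimethyl-11-[(2R,7aR)-4,4,7a-trimethyl-2,4,5,6,7,7a-hexahydro-1-benzofuran-2-yl]dodeca-2,4,6,8,10-pentaenal; 13 {(2E,4E)-3-methyl-5-[(1R)-2,6,6-trimethylcyclohex-2-en-1-yl]penta-2,4-dien-1-yl}triphenylphosphonium bromide
Product: 28 (all-E,5R,8R,6'R)-5,8-epoxy-5,8-dihydro-β,ε-carotene, via epsilon-ring ylide 27 (not isolated)
Conditions: NaOMe, MeOH/CH2Cl2, rt; then heptane, reflux; crystallise
Reagents that add atoms: none
Why: Wittig olefination of the C25 aldehyde with the semi-stabilised C15 ylide should form C11'=C12' and complete the C40 skeleton, thermal equilibration and crystallisation giving the all-E polyene while C5, C8 and C6' stay out of the reacting system under the basic, acid-free conditions.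

**Compound list**

1 | 2-methylpropanal | CC(C)C=O | starting material
2 | pent-1-en-3-one | CCC(=O)C=C | starting material
3 | 2,2-dimethyl-5-oxoheptanal | CCC(=O)CCC(C)(C)C=O | intermediate
4 | 2,4,4-trimethylcyclohex-2-en-1-one | CC1=CC(C)(C)CCC1=O | intermediate
5 | (1S)-2,4,4-trimethylcyclohex-2-en-1-ol | CC1=CC(C)(C)CC[C@@H]1O | intermediate
6 | tributyl(iodomethyl)stannane | CCCC[Sn](CCCC)(CCCC)CI | starting material
7 | tributyl({[(1S)-2,4,4-trimethylcyclohex-2-en-1-yl]oxy}methyl)stannane | CC1=CC(C)(C)CC[C@@H]1OC[Sn](CCCC)(CCCC)CCCC | intermediate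
8 | ({[(1S)-2,4,4-trimethylcyclohex-2-en-1-yl]oxy}methyl)lithium | CC1=CC(C)(C)CC[C@@H]1OC[Li] | intermediate
9 | [(1R)-2,6,6-trimethylcyclohex-2-en-1-yl]methanol | CC1=CCCC(C)(C)[C@H]1CO | intermediate
10 | (1R)-2,6,6-trimethylcyclohex-2-ene-1-carbaldehyde | CC1=CCCC(C)(C)[C@H]1C=O | intermediate
11 | (3E)-4-[(1R)-2,6,6-trimethylcyclohex-2-en-1-yl]but-3-en-2-one | CC1=CCCC(C)(C)[C@H]1/C=C/C(C)=O | intermediate
12 | (1E)-3-methyl-1-[(1R)-2,6,6-trimethylcyclohex-2-en-1-yl]penta-1,4-dien-3-ol (both epimers at the carbinol carbon) | CC1=CCCC(C)(C)[C@H]1/C=C/C(C)(O)C=C | intermediate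
13 | {(2E,4E)-3-methyl-5-[(1R)-2,6,6-trimethylcyclohex-2-en-1-yl]penta-2,4-dien-1-yl}triphenylphosphonium bromide | CC1=CCCC(C)(C)[C@H]1/C=C/C(C)=C/C[P+](c2ccccc2)(c3ccccc3)c4ccccc4.[Br-] | intermediate
14 | 2,6,6-trimethylcyclohex-1-ene-1-carbaldehyde | CC1=C(C=O)C(C)(C)CCC1 | starting material
15 | (2,6,6-trimethylcyclohex-1-en-1-yl)methanol | CC1=C(CO)C(C)(C)CCC1 | intermediate
16 | [(1R,6R)-2,2,6-trimethyl-7-oxabicyclo[4.1.0]heptan-1-yl]methanol | OC[C@@]12O[C@]1(C)CCCC2(C)C | intermediate
17 | (1S,6R)-2,2,6-trimethyl-7-oxabicyclo[4.1.0]heptane-1-carbaldehyde | O=C[C@@]12O[C@]1(C)CCCC2(C)C | intermediate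
18 | ethyl (2E,4E)-3-methyl-5-[(1S,6R)-2,2,6-trimethyl-7-oxabicyclo[4.1.0]heptan-1-yl]penta-2,4-dienoate | CCOC(=O)/C=C(\C)/C=C/[C@@]12O[C@]1(C)CCCC2(C)C | intermediate
19 | (2E,4E)-3-methyl-5-[(1S,6R)-2,2,6-trimethyl-7-oxabicyclo[4.1.0]heptan-1-yl]penta-2,4-dien-1-ol | OC/C=C(\C)/C=C/[C@@]12O[C@]1(C)CCCC2(C)C | intermediate
20 | (2E)-3-[(2R,7aR)-4,4,7a-trimethyl-2,4,5,6,7,7a-hexahydro-1-benzofuran-2-yl]but-2-en-1-ol | OC/C=C(\C)[C@H]1C=C2C(C)(C)CCC[C@@]2(C)O1 | intermediate
21 | (2E)-3-[(2R,7aR)-4,4,7a-trimethyl-2,4,5,6,7,7a-hexahydro-1-benzofuran-2-yl]but-2-en-1-yl methanesulfonate | CS(=O)(=O)OC/C=C(\C)[C@H]1C=C2C(C)(C)CCC[C@@]2(C)O1 | intermediate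
22 | (2R,7aR)-2-[(2E)-4-bromobut-2-en-2-yl]-4,4,7a-trimethyl-2,4,5,6,7,7a-hexahydro-1-benzofuran | BrC/C=C(\C)[C@H]1C=C2C(C)(C)CCC[C@@]2(C)O1 | intermediate
23 | {(2E)-3-[(2R,7aR)-4,4,7a-trimethyl-2,4,5,6,7,7a-hexahydro-1-benzofuran-2-yl]but-2-en-1-yl}triphenylphosphonium bromide | [Br-].c3ccccc3[P+](c4ccccc4)(c5ccccc5)C/C=C(\C)[C@H]1C=C2C(C)(C)CCC[C@@]2(C)O1 | intermediate
24 | (2E,4E,6E)-2,7-dimethylocta-2,4,6-trienedial | O=C/C(C)=C/C=C/C=C(\C)C=O | starting material
25 | triphenyl{(2E)-3-[(2R,7aR)-4,4,7a-trimethyl-2,4,5,6,7,7a-hexahydro-1-benzofuran-2-yl]but-2-en-1-ylidene}-λ5-phosphane | c3ccccc3P(c4ccccc4)(c5ccccc5)=C/C=C(\C)[C@H]1C=C2C(C)(C)CCC[C@@]2(C)O1 | intermediate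
26 | (2E,4E,6E,8E,10E)-2,7-dimethyl-11-[(2R,7aR)-4,4,7a-trimethyl-2,4,5,6,7,7a-hexahydro-1-benzofuran-2-yl]dodeca-2,4,6,8,10-pentaenal | O=C/C(C)=C/C=C/C=C(C)/C=C/C=C(\C)[C@H]1C=C2C(C)(C)CCC[C@@]2(C)O1 | intermediate
27 | triphenyl{(2E,4E)-3-methyl-5-[(1R)-2,6,6-trimethylcyclohex-2-en-1-yl]penta-2,4-dien-1-ylidene}-λ5-phosphane | CC1=CCCC(C)(C)[C@H]1/C=C/C(C)=C/C=P(c2ccccc2)(c3ccccc3)c4ccccc4 | intermediate
28 | (all-E,5R,8R,6'R)-5,8-epoxy-5,8-dihydro-β,ε-carotene | CC1=CCCC(C)(C)[C@H]1/C=C/C(C)=C/C=C/C(C)=C/C=C/C=C(C)/C=C/C=C(\C)[C@H]1C=C2C(C)(C)CCC[C@@]2(C)O1 | target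

**Step count and risks**

Total step count: 18. Longest linear sequence: 10 steps (steps 9–17, then step 18); the ε-ring branch is 9 steps (steps 1–8, then step 18).

Steps most likely to fail:

Step 14. The closure has no facial preference, so much of the material is expected to end with the wrong C8 configuration. The doubly allylic C8–O bond may also re-ionise during the three steps that follow. Capture of the cation by the free primary hydroxyl of a second molecule is a further drain. The fallback keeps the epoxide through the chain extension and moves the rearrangement to the apocarotenal stage, where only one Wittig step follows. It sets out from 19: bromination with CBr4, PPh3 and 2,6-lutidine in CH2Cl2 at 0 °C would give (1S,6R)-1-[(1E,3E)-5-bromo-3-methylpenta-1,3-dien-1-yl]-2,2,6-trimethyl-7-oxabicyclo[4.1.0]heptane F1. PPh3 in toluene would turn this into {(2E,4E)-3-methyl-5-[(1S,6R)-2,2,6-trimethyl-7-oxabicyclo[4.1.0]heptan-1-yl]penta-2,4-dien-1-yl}triphenylphosphonium bromide F2. NaOMe would give its ylide, triphenyl{(2E,4E)-3-methyl-5-[(1S,6R)-2,2,6-trimethyl-7-oxabicyclo[4.1.0]heptan-1-yl]penta-2,4-dien-1-ylidene}-λ5-phosphane F3, which with excess 24 should give (2E,4E,6E,8E,10E,12E)-2,7,11-trimethyl-13-[(1S,6R)-2,2,6-trimethyl-7-oxabicyclo[4.1.0]heptan-1-yl]trideca-2,4,6,8,10,12-hexaenal F4. Dilute HCl in CHCl3 would then effect the furanoid rearrangement on this apocarotenal, the C8 isomers would be separated by HPLC, and the (8R) isomer brings the route back at 26.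

Step 6. The phosphonate anion may remove the C6' proton (α to the aldehyde and allylic) faster than it adds to the hindered carbonyl, which would lower the enantiomeric purity or move the ring alkene into conjugation. The fallback replaces the basic olefination by a chromium-mediated one and an acylation. It sets out from 10: Takai olefination with CrCl2 and CHI3 in THF at 0 °C should give (6R)-6-[(E)-2-iodoethenyl]-1,5,5-trimethylcyclohex-1-ene F5. Iodine–lithium exchange with t-BuLi in Et2O at −78 °C would give {(E)-2-[(1R)-2,6,6-trimethylcyclohex-2-en-1-yl]ethenyl}lithium F6, and acylation of this with N-methoxy-N-methylacetamide, quenched with aq. NH4Cl, returns the route at 11.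

Step 4. The carbanion may undergo [1,2]-shift or be quenched before it reaches the hindered C6' terminus, so that the C6'–C7' bond is not formed or is formed at the wrong carbon. The fallback makes the same bond by a copper-catalysed anti-SN2' substitution from the enantiomeric carbinol. It sets out from 4: reduction with (3aS)-1-methyl-3,3-diphenyltetrahydro-1H,3H-pyrrolo[1,2-c][1,3,2]oxazaborole and BH3·SMe2 would give (1R)-2,4,4-trimethylcyclohex-2-en-1-ol F7. Esterification with pyridine-2-carboxylic acid, N,N'-dicyclohexylcarbodiimide and 4-(dimethylamino)pyridine would give (1R)-2,4,4-trimethylcyclohex-2-en-1-yl pyridine-2-carboxylate F8. Treatment with [dimethyl(propan-2-yloxy)silyl]methylmagnesium chloride F9 (made from the commercial chloromethylsilane and Mg) and CuBr·SMe2 in THF at −40 °C should deliver the silylmethyl group to C6' on the face opposite the leaving group, giving dimethyl(propan-2-yloxy){[(1R)-2,6,6-trimethylcyclohex-2-en-1-yl]methyl}silane F10. Tamao oxidation (H2O2, KF, KHCO3, THF/MeOH) returns the route at 9.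

**Further compounds**

F1 | step 14 | (1S,6R)-1-[(1E,3E)-5-bromo-3-methylpenta-1,3-dien-1-yl]-2,2,6-trimethyl-7-oxabicyclo[4.1.0]heptane | BrC/C=C(\C)/C=C/[C@@]12O[C@]1(C)CCCC2(C)C
F2 | step 14 | {(2E,4E)-3-methyl-5-[(1S,6R)-2,2,6-trimethyl-7-oxabicyclo[4.1.0]heptan-1-yl]penta-2,4-dien-1-yl}triphenylphosphonium bromide | [Br-].c3ccccc3[P+](c4ccccc4)(c5ccccc5)C/C=C(\C)/C=C/[C@@]12O[C@]1(C)CCCC2(C)C
F3 | step 14 | triphenyl{(2E,4E)-3-methyl-5-[(1S,6R)-2,2,6-trimethyl-7-oxabicyclo[4.1.0]heptan-1-yl]penta-2,4-dien-1-ylidene}-λ5-phosphane | c3ccccc3P(c4ccccc4)(c5ccccc5)=C/C=C(\C)/C=C/[C@@]12O[C@]1(C)CCCC2(C)C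
F4 | step 14 | (2E,4E,6E,8E,10E,12E)-2,7,11-trimethyl-13-[(1S,6R)-2,2,6-trimethyl-7-oxabicyclo[4.1.0]heptan-1-yl]trideca-2,4,6,8,10,12-hexaenal | O=C/C(C)=C/C=C/C=C(C)/C=C/C=C(\C)/C=C/[C@@]12O[C@]1(C)CCCC2(C)C
F5 | step 6 | (6R)-6-[(E)-2-iodoethenyl]-1,5,5-trimethylcyclohex-1-ene | CC1=CCCC(C)(C)[C@H]1/C=C/I
F6 | step 6 | {(E)-2-[(1R)-2,6,6-trimethylcyclohex-2-en-1-yl]ethenyl}lithium | CC1=CCCC(C)(C)[C@H]1/C=C/[Li]
F7 | step 4 | (1R)-2,4,4-trimethylcyclohex-2-en-1-ol | CC1=CC(C)(C)CC[C@H]1O
F8 | step 4 | (1R)-2,4,4-trimethylcyclohex-2-en-1-yl pyridine-2-carboxylate | CC1=CC(C)(C)CC[C@H]1OC(=O)c2ccccn2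
F9 | step 4 | [dimethyl(propan-2-yloxy)silyl]methylmagnesium chloride | CC(C)O[Si](C)(C)C[Mg]Cl
F10 | step 4 | dimethyl(propan-2-yloxy){[(1R)-2,6,6-trimethylcyclohex-2-en-1-yl]methyl}silane | CC1=CCCC(C)(C)[C@H]1C[Si](C)(C)OC(C)C
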